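The α,β-unsaturated γ-lactam (N, C10, C11, C12, C18) fused to the cyclohexene is cut at C12–C18 and C18–N, so C18 arrives last as carbon monoxide. In one operation palladium(II), held by the C10 amine, cleaves the vinylic C12–H bond that lies cis to C10 on the C11=C12 ring alkene, inserts CO and closes the lactam. The precursor is the des-C18 bicyclo[9.3.1] primary allylic amine carrying the 6-acetate, the C4 methylidene group and the (E)-C7=C8 alkene. It is assembled by copper-catalysed conjugate addition, a Shapiro formylation, sulfinimine propargylation, methylalumination and a silicon-mediated C5–C6 macrocyclisation.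

Key step: step 15

Remark: verticillane locants are used and coincide with bicyclo[9.3.1]pentadecane numbering (C1/C11 bridgeheads, C2–C10 long bridge, C12–C14 short bridge, C15 = CMe2, C18 = lactam C=O); the target is (1R,6S,10R), C1 is formally S in every des-C18 compound only because C18 changes the CIP ranking, and since the vinylic C7–H is also cis to the C9–C10 arm, site selectivity in step 15 is assumed to rest on palladacycle ring size (five versus six), not on C12–H being the only accessible vinylic C–H.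

Step 1
Reactants: 1 3-methylbut-3-en-1-ol
Product: 4 3-[(trimethylsilyl)methyl]but-3-en-1-ol, via dilithio dianion 2 (not isolated), via bis-silyl ether 3 (not isolated)
Conditions: n-BuLi (2.2 equiv), TMEDA, Et2O, 0 °C → rt; TMSCl (2.5 equiv), –78 °C → rt; K2CO3, MeOH, rt
Reagents that add atoms: chlorotrimethylsilane, C[Si](C)(C)Cl
Why: Alkoxide-directed allylic lithiation removes a methyl proton to give the O,C-dianion, which is silylated at both sites, and mild methanolysis then cleaves only the Si–O bond (directed allylic metalation/silylation).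

Step 2
Reactants: 4 3-[(trimethylsilyl)methyl]but-3-en-1-ol
Product: 5 4-bromo-2-[(trimethylsilyl)methyl]but-1-ene
Conditions: CBr4, PPh3, 2,6-lutidine (cat.), CH2Cl2, 0 °C
Reagents that add atoms: tetrabromomethane, BrC(Br)(Br)Br
Why: The Appel reaction converts the primary alcohol into the bromide by SN2 displacement of the alkoxyphosphonium ion under neutral conditions that leave the allylsilane intact.

Step 3
Reactants: 5 4-bromo-2-[(trimethylsilyl)methyl]but-1-ene; 6 2-methylcyclohex-2-en-1-one
Product: 9 (S)-2,2-dimethyl-3-{3-[(trimethylsilyl)methyl]but-3-en-1-yl}cyclohexan-1-one, via Grignard reagent 7 (not isolated), via magnesium enolate 8 (not isolated)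
Conditions: Mg, Et2O, rt; 6, Cu(OTf)2 (3 mol %), chiral imidazolinium NHC precursor (4 mol %), Et2O, –30 °C; MeI, DMPU, THF, –30 °C → rt
Reagents that add atoms: iodomethane, CI
Why: In this copper-catalysed asymmetric conjugate addition of a Grignard reagent to an α-methyl enone, the chiral NHC–copper catalyst (enantiomer chosen to give the S ketone) sets C1 by reagent-controlled facial delivery, and C-methylation of the regiodefined magnesium enolate builds the C15 gem-dimethyl group without a new stereocentre.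

Step 4
Reactants: 9 (S)-2,2-dimethyl-3-{3-[(trimethylsilyl)methyl]but-3-en-1-yl}cyclohexan-1-one
Product: 10 N'-[(1E,3S)-2,2-dimethyl-3-{3-[(trimethylsilyl)methyl]but-3-en-1-yl}cyclohexylidene]-2,4,6-tri(propan-2-yl)benzenesulfonohydrazide
Conditions: 2,4,6-triisopropylbenzenesulfonohydrazide, THF, 4 Å MS, rt
Reagents that add atoms: 2,4,6-triisopropylbenzenesulfonohydrazide, CC(C)c1cc(C(C)C)c(S(=O)(=O)NN)c(C(C)C)c1
Why: Hydrazone condensation places the sulfonamide arm anti to the quaternary C15, which is the geometry needed for syn α-deprotonation at C12.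

Step 5
Reactants: 10 N'-[(1E,3S)-2,2-dimethyl-3-{3-[(trimethylsilyl)methyl]but-3-en-1-yl}cyclohexylidene]-2,4,6-tri(propan-2-yl)benzenesulfonohydrazide
Product: 13 (S)-6,6-dimethyl-5-{3-[(trimethylsilyl)methyl]but-3-en-1-yl}cyclohex-1-ene-1-carbaldehyde, via dilithiated hydrazone 11 (not isolated), via vinyllithium 12 (not isolated)
Conditions: n-BuLi (2.2 equiv), THF, –78 → 0 °C; DMF, –78 °C → rt; H2O
Reagents that add atoms: N,N-dimethylformamide, CN(C)C=O
Why: In this Shapiro reaction the second deprotonation can occur only at C12 because C15 is quaternary, so loss of sulfinate and N2 gives the C11 vinyllithium with the C11=C12 bond regiospecifically, and formylation with DMF installs C10.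

Step 6
Reactants: 13 (S)-6,6-dimethyl-5-{3-[(trimethylsilyl)methyl]but-3-en-1-yl}cyclohex-1-ene-1-carbaldehyde; 14 (S)-2-methylpropane-2-sulfinamide
Product: 15 (S)-N-[(E)-{(5S)-6,6-dimethyl-5-{3-[(trimethylsilyl)methyl]but-3-en-1-yl}cyclohex-1-en-1-yl}methylidene]-2-methylpropane-2-sulfinamide
Conditions: Ti(OEt)4 (2 equiv), THF, rt → 50 °C
Reagents that add atoms: none
Why: Titanium(IV) ethoxide-mediated condensation of an enal with tert-butanesulfinamide gives the (E)-N-sulfinyl aldimine and does not affect the allylsilane.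

Step 7
Reactants: 15 (S)-N-[(E)-{(5S)-6,6-dimethyl-5-{3-[(trimethylsilyl)methyl]but-3-en-1-yl}cyclohex-1-en-1-yl}methylidene]-2-methylpropane-2-sulfinamide; 16 3-bromoprop-1-yne
Product: 18 (S)-N-{(1R)-1-[(5S)-6,6-dimethyl-5-{3-[(trimethylsilyl)methyl]but-3-en-1-yl}cyclohex-1-en-1-yl]but-3-yn-1-yl}-2-methylpropane-2-sulfinamide, via allenylzinc bromide 17 (not isolated)
Conditions: Zn dust (activated), THF, 0 °C → rt; H2O
Reagents that add atoms: none
Why: In this Barbier-type zinc propargylation of an N-tert-butanesulfinyl aldimine the allenylzinc attacks in an SE2′ sense through a closed chair transition state with zinc bound to nitrogen and the sulfinyl oxygen, so the (S)-sulfur directs C9 to the Re face of the imine and sets 10R by auxiliary control.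

Step 8
Reactants: 18 (S)-N-{(1R)-1-[(5S)-6,6-dimethyl-5-{3-[(trimethylsilyl)methyl]but-3-en-1-yl}cyclohex-1-en-1-yl]but-3-yn-1-yl}-2-methylpropane-2-sulfinamide
Product: 21 (S)-N-{(1R,3E)-1-[(5S)-6,6-dimethyl-5-{3-[(trimethylsilyl)methyl]but-3-en-1-yl}cyclohex-1-en-1-yl]-5-hydroxy-3-methylpent-3-en-1-yl}-2-methylpropane-2-sulfinamide, via alkenylalane 19 (not isolated), via lithium alanate 20 (not isolated)
Conditions: Me3Al (4 equiv), Cp2ZrCl2 (0.5 equiv), CH2Cl2, 0 °C → rt; concentrate; n-BuLi, THF, –30 °C; (CH2O)n, rt; aq. Rochelle salt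
Reagents that add atoms: trimethylaluminium, C[Al](C)C; formaldehyde (as paraformaldehyde), C=O
Why: Zirconocene-catalysed methylalumination of the terminal alkyne is a syn addition placing methyl on C8 and aluminium on C7, which fixes the (E)-C7=C8 geometry mechanistically, and the derived alanate is hydroxymethylated with retention to supply C6.

Step 9
Reactants: 21 (S)-N-{(1R,3E)-1-[(5S)-6,6-dimethyl-5-{3-[(trimethylsilyl)methyl]but-3-en-1-yl}cyclohex-1-en-1-yl]-5-hydroxy-3-methylpent-3-en-1-yl}-2-methylpropane-2-sulfinamide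
Product: 22 (S)-N-{(1R,3E)-1-[(5S)-6,6-dimethyl-5-{3-[(trimethylsilyl)methyl]but-3-en-1-yl}cyclohex-1-en-1-yl]-3-methyl-5-oxopent-3-en-1-yl}-2-methylpropane-2-sulfinamide
Conditions: MnO2 (activated, excess), CH2Cl2, rt
Reagents that add atoms: none
Why: Manganese dioxide oxidises the primary allylic alcohol chemoselectively to the (E)-enal under neutral conditions that spare the sulfinamide and the allylsilane.

Step 10
Reactants: 22 (S)-N-{(1R,3E)-1-[(5S)-6,6-dimethyl-5-{3-[(trimethylsilyl)methyl]but-3-en-1-yl}cyclohex-1-en-1-yl]-3-methyl-5-oxopent-3-en-1-yl}-2-methylpropane-2-sulfinamide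
Product: 23 (S)-N-[(1S,6RS,7E,10R)-6-hydroxy-8,15,15-trimethyl-4-methylidenebicyclo[9.3.1]pentadeca-7,11-dien-10-yl]-2-methylpropane-2-sulfinamide
Conditions: BF3·OEt2 (3 equiv), CH2Cl2 (1 mM, slow addition of 22), –78 °C; aq. NaHCO3
Reagents that add atoms: none
Why: In this intramolecular Hosomi–Sakurai allylation the 2-substituted allylsilane, the most nucleophilic π-system present, attacks the BF3-activated aldehyde carbon in an SE2′ sense (1,2-addition, as usual for β,β-disubstituted enals), forming C5–C6, closing the twelve-membered ring and unveiling the C4 methylidene group, while the C6 configuration is left to steps 11 and 12.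

Step 11
Reactants: 23 (S)-N-[(1S,6RS,7E,10R)-6-hydroxy-8,15,15-trimethyl-4-methylidenebicyclo[9.3.1]pentadeca-7,11-dien-10-yl]-2-methylpropane-2-sulfinamide
Product: 24 (S)-N-[(1S,7E,10R)-8,15,15-trimethyl-4-methylidene-6-oxobicyclo[9.3.1]pentadeca-7,11-dien-10-yl]-2-methylpropane-2-sulfinamide
Conditions: MnO2 (activated, excess), CH2Cl2, rt
Reagents that add atoms: none
Why: Allylic oxidation with manganese dioxide converges both C6 epimers on one enone under neutral conditions that should not move the β,γ-methylidene bond into conjugation.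

Step 12
Reactants: 24 (S)-N-[(1S,7E,10R)-8,15,15-trimethyl-4-methylidene-6-oxobicyclo[9.3.1]pentadeca-7,11-dien-10-yl]-2-methylpropane-2-sulfinamide
Product: 25 (S)-N-[(1S,6S,7E,10R)-6-hydroxy-8,15,15-trimethyl-4-methylidenebicyclo[9.3.1]pentadeca-7,11-dien-10-yl]-2-methylpropane-2-sulfinamide
Conditions: (R)-2-methyl-CBS-oxazaborolidine (0.5 equiv), catecholborane, toluene, –78 °C; MeOH, then H2O
Reagents that add atoms: none
Why: In the CBS reduction the (R)-oxazaborolidine treats the alkenyl arm (C7) as the large group and the C5 methylene as the small one, so hydride is delivered to the face that gives 6S by catalyst control, and catecholborane at –78 °C does not hydroborate the alkenes.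

Step 13
Reactants: 25 (S)-N-[(1S,6S,7E,10R)-6-hydroxy-8,15,15-trimethyl-4-methylidenebicyclo[9.3.1]pentadeca-7,11-dien-10-yl]-2-methylpropane-2-sulfinamide
Product: 26 (1S,6S,7E,10R)-10-{[(S)-tert-butylsulfinyl]amino}-8,15,15-trimethyl-4-methylidenebicyclo[9.3.1]pentadeca-7,11-dien-6-yl acetate
Conditions: Ac2O, Et3N, DMAP (cat.), CH2Cl2, 0 °C
Reagents that add atoms: acetic anhydride, CC(=O)OC(C)=O
Why: DMAP-catalysed acetylation esterifies the secondary alcohol with retention at C6, and the sulfinamide N–H is not acylated under these conditions.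

Step 14
Reactants: 26 (1S,6S,7E,10R)-10-{[(S)-tert-butylsulfinyl]amino}-8,15,15-trimethyl-4-methylidenebicyclo[9.3.1]pentadeca-7,11-dien-6-yl acetate
Product: 27 (1S,6S,7E,10R)-10-amino-8,15,15-trimethyl-4-methylidenebicyclo[9.3.1]pentadeca-7,11-dien-6-yl acetate
Conditions: HCl (4 M in dioxane, 3 equiv), MeOH, 0 °C, 20 min; aq. NaHCO3
Reagents that add atoms: none
Why: Acidic methanolysis cleaves the S–N bond of the tert-butanesulfinamide within minutes at 0 °C, conditions under which the secondary acetate and the alkenes should persist, and bicarbonate liberates the free primary amine.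

Step 15
Reactants: 27 (1S,6S,7E,10R)-10-amino-8,15,15-trimethyl-4-methylidenebicyclo[9.3.1]pentadeca-7,11-dien-6-yl acetate; 28 carbon monoxide
Product: 31 cespitulactam E, via azapalladacycle 29 (not isolated), via acylpalladacycle 30 (not isolated)
Conditions: Pd(OAc)2 (10 mol %), Cu(OAc)2 (2.2 equiv), PivOH (1 equiv), CO (1 atm), toluene, 80 °C
Reagents that add atoms: none
Why: The free amine binds Pd(II) and carboxylate-assisted concerted metalation–deprotonation breaks the vinylic C12–H bond cis to C10, giving the five-membered azapalladacycle (N, C10, C11, C12, Pd); CO inserts into the Pd–C12 bond to give the six-membered acylpalladacycle, and C18–N reductive elimination releases the lactam while Cu(II) returns Pd(0) to Pd(II). The closest known reaction type is the Pd(II)-catalysed amine-directed oxidative C–H carbonylation that converts benzylamines into isoindolinones and allylamines into 1,5-dihydropyrrol-2-ones. The five-membered lactam ring (N–C10–C11=C12–C18) closes in that reductive elimination, by contraction of the six-membered acylpalladacycle with extrusion of palladium, the endocyclic C11=C12 bond holding C10 and C12 cis. No stereocentre is created and C1, C6 and C10 are not touched (C1 changes from S to R in CIP ranking only). The step needs site selectivity for C12–H over the vinylic C7–H, which would require a six-membered palladacycle bridging the macrocycle, and over the C4 methylidene C–H bonds, which cannot chelate; it also needs the allylic acetate to survive, which phosphine-free palladium under CO with excess Cu(II) should allow by keeping Pd(0) short-lived.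

Compound list
1 | 3-methylbut-3-en-1-ol | C=C(C)CCO | starting material
2 | dilithio O,C-dianion of 3-methylbut-3-en-1-ol | [Li]OCCC(=C)C[Li] | intermediate
3 | trimethyl{2-methylidene-4-[(trimethylsilyl)oxy]butyl}silane | C=C(C[Si](C)(C)C)CCO[Si](C)(C)C | intermediate
4 | 3-[(trimethylsilyl)methyl]but-3-en-1-ol | C=C(C[Si](C)(C)C)CCO | intermediate
5 | 4-bromo-2-[(trimethylsilyl)methyl]but-1-ene | C=C(C[Si](C)(C)C)CCBr | intermediate
6 | 2-methylcyclohex-2-en-1-one | CC1=CCCCC1=O | starting material
7 | {3-[(trimethylsilyl)methyl]but-3-en-1-yl}magnesium bromide | C=C(C[Si](C)(C)C)CC[Mg]Br | intermediate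
8 | bromomagnesium (S)-2-methyl-3-{3-[(trimethylsilyl)methyl]but-3-en-1-yl}cyclohex-1-en-1-olate | C=C(C[Si](C)(C)C)CC[C@@H]1CCCC(O[Mg]Br)=C1C | intermediate
9 | (S)-2,2-dimethyl-3-{3-[(trimethylsilyl)methyl]but-3-en-1-yl}cyclohexan-1-one | C=C(C[Si](C)(C)C)CC[C@@H]1CCCC(=O)C1(C)C | intermediate
10 | N'-[(1E,3S)-2,2-dimethyl-3-{3-[(trimethylsilyl)methyl]but-3-en-1-yl}cyclohexylidene]-2,4,6-tri(propan-2-yl)benzenesulfonohydrazide | C=C(C[Si](C)(C)C)CC[C@@H]1CCC/C(=N\NS(=O)(=O)c2c(C(C)C)cc(C(C)C)cc2C(C)C)C1(C)C | intermediate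
11 | N,C12-dilithiated hydrazone of 10, drawn as the aza-enolate | C=C(C[Si](C)(C)C)CC[C@@H]1CCC=C(N([Li])N([Li])S(=O)(=O)c2c(C(C)C)cc(C(C)C)cc2C(C)C)C1(C)C | intermediate
12 | [(5S)-6,6-dimethyl-5-{3-[(trimethylsilyl)methyl]but-3-en-1-yl}cyclohex-1-en-1-yl]lithium | C=C(C[Si](C)(C)C)CC[C@@H]1CCC=C([Li])C1(C)C | intermediate
13 | (S)-6,6-dimethyl-5-{3-[(trimethylsilyl)methyl]but-3-en-1-yl}cyclohex-1-ene-1-carbaldehyde | C=C(C[Si](C)(C)C)CC[C@@H]1CCC=C(C=O)C1(C)C | intermediate
14 | (S)-2-methylpropane-2-sulfinamide | CC(C)(C)[S@](=O)N | starting material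
15 | (S)-N-[(E)-{(5S)-6,6-dimethyl-5-{3-[(trimethylsilyl)methyl]but-3-en-1-yl}cyclohex-1-en-1-yl}methylidene]-2-methylpropane-2-sulfinamide | C=C(C[Si](C)(C)C)CC[C@@H]1CCC=C(/C=N/[S@@](=O)C(C)(C)C)C1(C)C | intermediate
16 | 3-bromoprop-1-yne | C#CCBr | starting material
17 | propa-1,2-dien-1-ylzinc bromide | C=C=C[Zn]Br | intermediate
18 | (S)-N-{(1R)-1-[(5S)-6,6-dimethyl-5-{3-[(trimethylsilyl)methyl]but-3-en-1-yl}cyclohex-1-en-1-yl]but-3-yn-1-yl}-2-methylpropane-2-sulfinamide | C=C(C[Si](C)(C)C)CC[C@@H]1CCC=C([C@@H](CC#C)N[S@@](=O)C(C)(C)C)C1(C)C | intermediate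
19 | (E)-C7 dimethylalane of the methylaluminated alkyne, N-aluminated | C=C(C[Si](C)(C)C)CC[C@@H]1CCC=C([C@@H](C/C(C)=C/[Al](C)C)N([Al](C)C)[S@@](=O)C(C)(C)C)C1(C)C | intermediate
20 | lithium butyl(dimethyl)alkenylalanate derived from 19 | [Li+].C=C(C[Si](C)(C)C)CC[C@@H]1CCC=C([C@@H](C/C(C)=C/[Al-](C)(C)CCCC)N([Al](C)C)[S@@](=O)C(C)(C)C)C1(C)C | intermediate
21 | (S)-N-{(1R,3E)-1-[(5S)-6,6-dimethyl-5-{3-[(trimethylsilyl)methyl]but-3-en-1-yl}cyclohex-1-en-1-yl]-5-hydroxy-3-methylpent-3-en-1-yl}-2-methylpropane-2-sulfinamide | C=C(C[Si](C)(C)C)CC[C@@H]1CCC=C([C@@H](C/C(C)=C/CO)N[S@@](=O)C(C)(C)C)C1(C)C | intermediate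
22 | (S)-N-{(1R,3E)-1-[(5S)-6,6-dimethyl-5-{3-[(trimethylsilyl)methyl]but-3-en-1-yl}cyclohex-1-en-1-yl]-3-methyl-5-oxopent-3-en-1-yl}-2-methylpropane-2-sulfinamide | C=C(C[Si](C)(C)C)CC[C@@H]1CCC=C([C@@H](C/C(C)=C/C=O)N[S@@](=O)C(C)(C)C)C1(C)C | intermediate
23 | (S)-N-[(1S,6RS,7E,10R)-6-hydroxy-8,15,15-trimethyl-4-methylidenebicyclo[9.3.1]pentadeca-7,11-dien-10-yl]-2-methylpropane-2-sulfinamide (C6 epimers) | C=C1CC[C@@H]2CCC=C([C@@H](C/C(C)=C/C(O)C1)N[S@@](=O)C(C)(C)C)C2(C)C | intermediate
24 | (S)-N-[(1S,7E,10R)-8,15,15-trimethyl-4-methylidene-6-oxobicyclo[9.3.1]pentadeca-7,11-dien-10-yl]-2-methylpropane-2-sulfinamide | C=C1CC[C@@H]2CCC=C([C@@H](C/C(C)=C/C(=O)C1)N[S@@](=O)C(C)(C)C)C2(C)C | intermediate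
25 | (S)-N-[(1S,6S,7E,10R)-6-hydroxy-8,15,15-trimethyl-4-methylidenebicyclo[9.3.1]pentadeca-7,11-dien-10-yl]-2-methylpropane-2-sulfinamide | C=C1CC[C@@H]2CCC=C([C@@H](C/C(C)=C/[C@@H](O)C1)N[S@@](=O)C(C)(C)C)C2(C)C | intermediate
26 | (1S,6S,7E,10R)-10-{[(S)-tert-butylsulfinyl]amino}-8,15,15-trimethyl-4-methylidenebicyclo[9.3.1]pentadeca-7,11-dien-6-yl acetate | C=C1CC[C@@H]2CCC=C([C@@H](C/C(C)=C/[C@@H](OC(C)=O)C1)N[S@@](=O)C(C)(C)C)C2(C)C | intermediate
27 | (1S,6S,7E,10R)-10-amino-8,15,15-trimethyl-4-methylidenebicyclo[9.3.1]pentadeca-7,11-dien-6-yl acetate (des-C18 macrocyclic allylic amine) | C=C1CC[C@@H]2CCC=C([C@@H](C/C(C)=C/[C@@H](OC(C)=O)C1)N)C2(C)C | intermediate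
28 | carbon monoxide | [C-]#[O+] | starting material
29 | five-membered azapalladacycle (N, C10, C11, C12, Pd), drawn as the monomeric acetate | C=C1CC[C@@H]2CCC3=C([C@@H](C/C(C)=C/[C@@H](OC(C)=O)C1)[NH2+][Pd-]3OC(C)=O)C2(C)C | intermediate
30 | six-membered acylpalladacycle (N, C10, C11, C12, C18, Pd), drawn as the monomeric acetate | C=C1CC[C@@H]2CCC3=C([C@@H](C/C(C)=C/[C@@H](OC(C)=O)C1)[NH2+][Pd-](OC(C)=O)C3=O)C2(C)C | intermediate
31 | cespitulactam E, (1R,6S,10R) | C=C1CC[C@@H]2CCC3=C([C@@H](C/C(C)=C/[C@@H](OC(C)=O)C1)NC3=O)C2(C)C | target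

Total step count: 15
Longest linear sequence: 15 steps (from 1 to 31)

Steps most likely to fail

1. Step 15 (directed carbonylation). Palladium may be sequestered as an unreactive bis(amine) complex, the amine may be carbonylated to a urea, C–H cleavage may occur at C7 through the six-membered palladacycle, or Pd(0) may ionise the allylic acetate. Fallback: starting from 27, amide coupling with picolinic acid (EDC, HOBt, CH2Cl2) would give the N-picolinoyl amine F1. Its N,N-bidentate amidate enforces the five-membered palladacycle at C12 and excludes bis(amine) binding and urea formation. Oxidative carbonylation (Pd(OAc)2, AgOAc, CO, toluene, 100 °C) would then give the N-picolinoyl lactam F2. Brief ammonolysis (NH3, MeOH, 0 °C) removes the exocyclic acyl group of this imide faster than the acetate and returns the route to 31.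

2. Step 10 (Sakurai macrocyclisation). Intermolecular oligomerisation, protodesilylation, E/Z scrambling of the Lewis-acid-bound enal or Lewis-acid damage to the sulfinamide may compete with ring closure. Fallback: starting from 22, ipso-bromodesilylation (NBS, 1.0 equiv, propylene oxide, CH2Cl2, –78 °C; the silylmethyl alkene is by far the most nucleophilic site) would give the allylic bromide F3. Nozaki–Hiyama allylation (CrCl2, THF, high dilution, rt) would then close the same C5–C6 bond through an allylchromium(III) species under neutral conditions and rejoin the route at 23.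

3. Step 8 (methylalumination/hydroxymethylation). The aluminated sulfinamide may retard or misdirect the carbometalation, or the alanate may fail to capture formaldehyde cleanly. Fallback: starting from 18, double deprotonation (n-BuLi, 2.2 equiv, THF, –78 °C) and paraformaldehyde would give the propargylic alcohol F4. Hydroxyl-directed trans-hydroalumination (LiAlH4, NaOMe, THF) followed by iodinolysis would give the (Z)-3-iodo allylic alcohol F5. Coupling with Me2CuLi (Et2O, 0 °C) replaces iodine by methyl with retention and returns the route to 21.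

Further compounds
F1 | step 15 | (1S,6S,7E,10R)-8,15,15-trimethyl-4-methylidene-10-(pyridine-2-carboxamido)bicyclo[9.3.1]pentadeca-7,11-dien-6-yl acetate | C=C1CC[C@@H]2CCC=C([C@@H](C/C(C)=C/[C@@H](OC(C)=O)C1)NC(=O)c3ccccn3)C2(C)C
F2 | step 15 | N-(pyridine-2-carbonyl)cespitulactam E | C=C1CC[C@@H]2CCC3=C([C@@H](C/C(C)=C/[C@@H](OC(C)=O)C1)N(C(=O)c4ccccn4)C3=O)C2(C)C
F3 | step 10 | (S)-N-{(1R,3E)-1-[(5S)-5-[3-(bromomethyl)but-3-en-1-yl]-6,6-dimethylcyclohex-1-en-1-yl]-3-methyl-5-oxopent-3-en-1-yl}-2-methylpropane-2-sulfinamide | C=C(CBr)CC[C@@H]1CCC=C([C@@H](C/C(C)=C/C=O)N[S@@](=O)C(C)(C)C)C1(C)C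
F4 | step 8 | (S)-N-{(1R)-1-[(5S)-6,6-dimethyl-5-{3-[(trimethylsilyl)methyl]but-3-en-1-yl}cyclohex-1-en-1-yl]-5-hydroxypent-3-yn-1-yl}-2-methylpropane-2-sulfinamide | C=C(C[Si](C)(C)C)CC[C@@H]1CCC=C([C@@H](CC#CCO)N[S@@](=O)C(C)(C)C)C1(C)C
F5 | step 8 | (S)-N-{(1R,3Z)-1-[(5S)-6,6-dimethyl-5-{3-[(trimethylsilyl)methyl]but-3-en-1-yl}cyclohex-1-en-1-yl]-5-hydroxy-3-iodopent-3-en-1-yl}-2-methylpropane-2-sulfinamide | C=C(C[Si](C)(C)C)CC[C@@H]1CCC=C([C@@H](C/C(I)=C/CO)N[S@@](=O)C(C)(C)C)C1(C)C
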